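**Retrosynthetic overview**

1. Target 17 is an all-trans 1-aryltetralin: ring A (guaiacyl benzo ring), ring B (C1–C4 carbocycle), pendant syringyl ring on C1. The late steps only remove one activating ester from C3 with thermodynamic C3 epimerisation, reduce the C3 ester, and unmask the silyl and benzyl ethers.
2. Key disconnection: ring B by a formal [3+3] annulation that makes C3–C4 and C1–C8a at once, from the cis-cyclopropane-1,1-diester 8 (C1–C2–C3 unit; its C1–C3 bond is the cyclopropane bond that breaks) and the benzylic acetate 10 (C4–C4a–C8a unit).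
3. Enabling feature: C1 is a benzylic carbon bearing the electron-rich syringyl ring and lies 1,3 to C3, whose CH2OH is a reduced carboxyl, so C1 and C3 are the donor and acceptor termini of a donor–acceptor cyclopropane. In ring A, C8a is para to the C6 methoxy group (nucleophilic) and the benzylic C4 sits on C4a, para to the C7 oxygen (cation-stabilised), which makes the guaiacyl unit the matching 1,3-ambiphile.
4. Stereocontrol: one catalytic event (copper/bis(oxazoline) cyclopropanation of Z-alkene 5) fixes C1 and C2 in 8. C1 is transferred with inversion in the key step (cis-8 gives 1,2-trans), and C3 follows by equilibration.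
5. Ring order: the temporary cyclopropane first, then ring B. Ring A and the syringyl ring are bought (O-benzylvanillyl alcohol, syringaldehyde); the Z-alkene comes from Still–Gennari olefination and reduction.

Key step: step 8

Remark: tetralin intermediates carry the locants of the target skeleton (C1 bears the syringyl ring, C2 and C3 the one-carbon groups, C4 is the benzylic CH2), and the antipode of the copper ligand that delivers (2S,3S)-8 is assumed to be fixed in a pilot run.

**Route**

Step 1
Reactants: 1 syringaldehyde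
Product: 2 4-(benzyloxy)-3,5-dimethoxybenzaldehyde
Conditions: BnBr, K2CO3, DMF, 60 °C
Reagents that add atoms: benzyl bromide, BrCc1ccccc1
Why: Williamson O-alkylation of the phenoxide masks the syringyl phenol as a benzyl ether that should survive every later step until the final hydrogenolysis.

Step 2
Reactants: 2 4-(benzyloxy)-3,5-dimethoxybenzaldehyde
Product: 3 methyl (2Z)-3-[4-(benzyloxy)-3,5-dimethoxyphenyl]prop-2-enoate
Conditions: (CF3CH2O)2P(O)CH2CO2Me, KN(SiMe3)2, 18-crown-6, THF, −78 °C
Reagents that add atoms: methyl bis(2,2,2-trifluoroethyl)phosphonoacetate, COC(=O)CP(=O)(OCC(F)(F)F)OCC(F)(F)F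
Why: Still–Gennari olefination, in which fast irreversible collapse of the oxaphosphetane from the electron-poor phosphonate under dissociating conditions should deliver the Z enoate.

Step 3
Reactants: 3 Z enoate
Product: 4 (2Z)-3-[4-(benzyloxy)-3,5-dimethoxyphenyl]prop-2-en-1-ol
Conditions: i-Bu2AlH, CH2Cl2, −78 °C
Reagents that add atoms: none
Why: 1,2-reduction of the enoate by i-Bu2AlH at low temperature is expected to give the allylic alcohol without touching the alkene geometry.

Step 4
Reactants: 4 Z allylic alcohol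
Product: 5 {[(2Z)-3-[4-(benzyloxy)-3,5-dimethoxyphenyl]prop-2-en-1-yl]oxy}(tert-butyl)diphenylsilane
Conditions: t-BuPh2SiCl, imidazole, CH2Cl2, 0 °C to rt
Reagents that add atoms: tert-butyl(chloro)diphenylsilane, CC(C)(C)[Si](Cl)(c1ccccc1)c1ccccc1
Why: imidazole-promoted silylation gives a bulky, weakly basic ether that should neither form oxonium ylides in step 6 nor ionise or participate in step 8.

Step 5
Reactants: 6 dimethyl malonate
Product: 7 phenyliodonium bis(methoxycarbonyl)methanide
Conditions: PhI(OAc)2, KOH, MeCN, 0 °C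
Reagents that add atoms: (diacetoxyiodo)benzene, CC(=O)OI(OC(C)=O)c1ccccc1
Why: ligand exchange of the malonate anion on the hypervalent iodine reagent is the standard preparation of this iodonium ylide, a carbene precursor.

Step 6
Reactants: 5 Z allylic silyl ether; 7 iodonium ylide
Product: 8 dimethyl (2S,3S)-2-[4-(benzyloxy)-3,5-dimethoxyphenyl]-3-({[tert-butyl(diphenyl)silyl]oxy}methyl)cyclopropane-1,1-dicarboxylate (aryl cis to CH2OSi)
Conditions: Cu(MeCN)4PF6 (10 mol%), chiral side-arm bis(oxazoline) ligand (12 mol%), 4 Å MS, toluene, 0 °C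
Reagents that add atoms: none
Why: copper-catalysed asymmetric carbene transfer (cyclopropanation) to a cis-1,2-disubstituted alkene, in which concerted syn addition carries the Z geometry into the cis aryl/CH2OSi relationship and the chiral bis(oxazoline)–copper carbene selects the alkene face, setting both stereocentres.

Step 7
Reactants: 9 [4-(benzyloxy)-3-methoxyphenyl]methanol
Product: 10 4-(benzyloxy)-3-methoxybenzyl acetate
Conditions: Ac2O, pyridine, DMAP (cat.), CH2Cl2, 0 °C to rt
Reagents that add atoms: acetic anhydride, CC(=O)OC(C)=O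
Why: DMAP-catalysed acylation removes the nucleophilic hydroxyl (so 8 cannot be O-alkylated in step 8) while leaving a benzylic leaving group that a Lewis acid can ionise.

Step 8
Reactants: 8 cis-cyclopropane diester; 10 4-(benzyloxy)-3-methoxybenzyl acetate
Product: 12 dimethyl (1R,2S)-7-(benzyloxy)-1-[4-(benzyloxy)-3,5-dimethoxyphenyl]-2-({[tert-butyl(diphenyl)silyl]oxy}methyl)-6-methoxy-1,4-dihydronaphthalene-3,3(2H)-dicarboxylate, via ring-opened malonate 11 (not isolated)
Conditions: Sc(OTf)3 (10 mol%), 4 Å MS, ClCH2CH2Cl, 0 to 50 °C, slow addition of 10 (1.2 equiv)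
Reagents that add atoms: none
Why: Proposed new method: Sc(OTf)3 chelates the geminal diester of 8, the arene of 10 attacks the aryl-bearing cyclopropane carbon through its position para to OMe (Friedel–Crafts ring-opening, SN2-like) to give the scandium-bound malonate 11, whose benzylic acetate then ionises to a para-benzyloxybenzyl cation that is captured by the malonate carbon. The closest known reaction types are the Lewis-acid-catalysed formal [3+3] annulation of donor–acceptor cyclopropanes with 2-indolylmethanols, the Friedel–Crafts ring-opening of such cyclopropanes by electron-rich arenes with inversion, and the Lewis-acid-catalysed benzylation of 1,3-dicarbonyl compounds by benzylic acetates. Ring B is closed by a 6-exo-tet alkylation of the malonate carbon at the benzylic carbon (6-endo-trig if the acetate has fully ionised to the quinone-methide-like cation). C1 is set by inversion at the cyclopropane carbon, which turns the cis aryl/CH2OSi relationship of 8 into the 1,2-trans relationship of 12, while C2 is carried over untouched and, not being epimerisable, would turn any loss of stereospecificity into a separable C1 epimer and not into the enantiomer. The step needs attack through the ring A carbon para to OMe (the only activated position that can also close a six-membered ring, the position para to the benzyloxy group being occupied by the CH2OAc carbon), cleavage of the aryl–malonate cyclopropane bond (secured by donor and acceptor on its two ends), and cross-coupling ahead of self-benzylation of 10 (addressed by slow addition of 10 to 8 and catalyst, and by the acetate, which unlike the free alcohol cannot O-alkylate 8).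

Step 9
Reactants: 12 tetralin 3,3-diester
Product: 13 methyl (1R,2S,3RS)-7-(benzyloxy)-1-[4-(benzyloxy)-3,5-dimethoxyphenyl]-2-({[tert-butyl(diphenyl)silyl]oxy}methyl)-6-methoxy-1,2,3,4-tetrahydronaphthalene-3-carboxylate (mixture of C3 epimers)
Conditions: LiCl, H2O, DMSO, 160 °C
Reagents that add atoms: none
Why: Krapcho dealkoxycarbonylation (chloride attack on a methyl ester, then loss of CO2) removes the activating ester, and the resulting enolate is protonated without reliable facial control, hence the epimer mixture at C3.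

Step 10
Reactants: 13 C3-epimeric esters
Product: 14 methyl (1R,2S,3S)-7-(benzyloxy)-1-[4-(benzyloxy)-3,5-dimethoxyphenyl]-2-({[tert-butyl(diphenyl)silyl]oxy}methyl)-6-methoxy-1,2,3,4-tetrahydronaphthalene-3-carboxylate
Conditions: NaOMe (0.3 equiv), MeOH/THF, 50 °C
Reagents that add atoms: none
Why: base-mediated epimerisation alpha to the ester under thermodynamic control should favour the 2,3-trans ester with all three ring B substituents equatorial (the cis epimer is resubmitted), while C1 and C2 carry no acidic hydrogen and keep their configuration.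

Step 11
Reactants: 14 all-trans ester
Product: 15 [(1R,2S,3S)-7-(benzyloxy)-1-[4-(benzyloxy)-3,5-dimethoxyphenyl]-2-({[tert-butyl(diphenyl)silyl]oxy}methyl)-6-methoxy-1,2,3,4-tetrahydronaphthalen-3-yl]methanol
Conditions: LiAlH4, THF, 0 °C
Reagents that add atoms: none
Why: hydride reduction of the ester to the primary alcohol leaves silyl ether, benzyl ethers and all stereocentres untouched.

Step 12
Reactants: 15 silyl-protected alcohol
Product: 16 [(1R,2S,3S)-7-(benzyloxy)-1-[4-(benzyloxy)-3,5-dimethoxyphenyl]-6-methoxy-1,2,3,4-tetrahydronaphthalene-2,3-diyl]dimethanol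
Conditions: Bu4NF, THF, rt
Reagents that add atoms: none
Why: fluoride-mediated desilylation frees the C2 hydroxymethyl group, now safely after the ester that could have lactonised onto it has been reduced.

Step 13
Reactants: 16 dibenzyl diol
Product: 17 (6S,7S,8R)-8-(4-hydroxy-3,5-dimethoxyphenyl)-6,7-bis(hydroxymethyl)-3-methoxy-5,6,7,8-tetrahydronaphthalen-2-ol
Conditions: H2 (1 atm), 10% Pd/C, EtOAc/MeOH, rt
Reagents that add atoms: none
Why: hydrogenolysis of the two aryl benzyl ethers releases both phenols without affecting the C–C framework or the stereocentres, since C1 has no benzylic C–O bond to cleave.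

**Compound list**

1 | syringaldehyde (4-hydroxy-3,5-dimethoxybenzaldehyde) | COc1cc(C=O)cc(OC)c1O | starting material
2 | 4-(benzyloxy)-3,5-dimethoxybenzaldehyde | COc1cc(C=O)cc(OC)c1OCc1ccccc1 | intermediate
3 | methyl (2Z)-3-[4-(benzyloxy)-3,5-dimethoxyphenyl]prop-2-enoate | COC(=O)/C=C\c1cc(OC)c(OCc2ccccc2)c(OC)c1 | intermediate
4 | (2Z)-3-[4-(benzyloxy)-3,5-dimethoxyphenyl]prop-2-en-1-ol | OC/C=C\c1cc(OC)c(OCc2ccccc2)c(OC)c1 | intermediate
5 | {[(2Z)-3-[4-(benzyloxy)-3,5-dimethoxyphenyl]prop-2-en-1-yl]oxy}(tert-butyl)diphenylsilane | CC(C)(C)[Si](OC/C=C\c1cc(OC)c(OCc2ccccc2)c(OC)c1)(c1ccccc1)c1ccccc1 | intermediate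
6 | dimethyl malonate | COC(=O)CC(=O)OC | starting material
7 | phenyliodonium bis(methoxycarbonyl)methanide | COC(=O)[C-](C(=O)OC)[I+]c1ccccc1 | intermediate
8 | dimethyl (2S,3S)-2-[4-(benzyloxy)-3,5-dimethoxyphenyl]-3-({[tert-butyl(diphenyl)silyl]oxy}methyl)cyclopropane-1,1-dicarboxylate (aryl cis to CH2OSi) | [C@@H]1(c2cc(OC)c(OCc3ccccc3)c(OC)c2)[C@H](CO[Si](c2ccccc2)(c2ccccc2)C(C)(C)C)C1(C(=O)OC)C(=O)OC | intermediate
9 | [4-(benzyloxy)-3-methoxyphenyl]methanol | COc1cc(CO)ccc1OCc1ccccc1 | starting material
10 | 4-(benzyloxy)-3-methoxybenzyl acetate | COc1cc(COC(C)=O)ccc1OCc1ccccc1 | intermediate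
11 | dimethyl 2-[(1R,2S)-1-[2-(acetoxymethyl)-5-(benzyloxy)-4-methoxyphenyl]-1-[4-(benzyloxy)-3,5-dimethoxyphenyl]-3-{[tert-butyl(diphenyl)silyl]oxy}propan-2-yl]propanedioate | COc1cc(COC(C)=O)c(cc1OCc1ccccc1)[C@@H](c1cc(OC)c(OCc2ccccc2)c(OC)c1)[C@H](CO[Si](c1ccccc1)(c1ccccc1)C(C)(C)C)C(C(=O)OC)C(=O)OC | intermediate
12 | dimethyl (1R,2S)-7-(benzyloxy)-1-[4-(benzyloxy)-3,5-dimethoxyphenyl]-2-({[tert-butyl(diphenyl)silyl]oxy}methyl)-6-methoxy-1,4-dihydronaphthalene-3,3(2H)-dicarboxylate | COc1cc2c(cc1OCc1ccccc1)[C@@H](c1cc(OC)c(OCc3ccccc3)c(OC)c1)[C@H](CO[Si](c1ccccc1)(c1ccccc1)C(C)(C)C)C(C(=O)OC)(C(=O)OC)C2 | intermediate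
13 | methyl (1R,2S,3RS)-7-(benzyloxy)-1-[4-(benzyloxy)-3,5-dimethoxyphenyl]-2-({[tert-butyl(diphenyl)silyl]oxy}methyl)-6-methoxy-1,2,3,4-tetrahydronaphthalene-3-carboxylate (mixture of C3 epimers) | COc1cc2c(cc1OCc1ccccc1)[C@@H](c1cc(OC)c(OCc3ccccc3)c(OC)c1)[C@H](CO[Si](c1ccccc1)(c1ccccc1)C(C)(C)C)C(C(=O)OC)C2 | intermediate
14 | methyl (1R,2S,3S)-7-(benzyloxy)-1-[4-(benzyloxy)-3,5-dimethoxyphenyl]-2-({[tert-butyl(diphenyl)silyl]oxy}methyl)-6-methoxy-1,2,3,4-tetrahydronaphthalene-3-carboxylate | COc1cc2c(cc1OCc1ccccc1)[C@@H](c1cc(OC)c(OCc3ccccc3)c(OC)c1)[C@H](CO[Si](c1ccccc1)(c1ccccc1)C(C)(C)C)[C@@H](C(=O)OC)C2 | intermediate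
15 | [(1R,2S,3S)-7-(benzyloxy)-1-[4-(benzyloxy)-3,5-dimethoxyphenyl]-2-({[tert-butyl(diphenyl)silyl]oxy}methyl)-6-methoxy-1,2,3,4-tetrahydronaphthalen-3-yl]methanol | COc1cc2c(cc1OCc1ccccc1)[C@@H](c1cc(OC)c(OCc3ccccc3)c(OC)c1)[C@H](CO[Si](c1ccccc1)(c1ccccc1)C(C)(C)C)[C@@H](CO)C2 | intermediate
16 | [(1R,2S,3S)-7-(benzyloxy)-1-[4-(benzyloxy)-3,5-dimethoxyphenyl]-6-methoxy-1,2,3,4-tetrahydronaphthalene-2,3-diyl]dimethanol | COc1cc2c(cc1OCc1ccccc1)[C@@H](c1cc(OC)c(OCc3ccccc3)c(OC)c1)[C@H](CO)[C@@H](CO)C2 | intermediate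
17 | (6S,7S,8R)-8-(4-hydroxy-3,5-dimethoxyphenyl)-6,7-bis(hydroxymethyl)-3-methoxy-5,6,7,8-tetrahydronaphthalen-2-ol (route locants 1R,2S,3S) | COc1cc2c(cc1O)[C@@H](c1cc(OC)c(O)c(OC)c1)[C@H](CO)[C@@H](CO)C2 | target

**Step count and risks**

Total steps: 13. Longest linear sequence: 11 steps (steps 1, 2, 3, 4, 6, 8, 9, 10, 11, 12, 13).

Steps most likely to fail:

1. Step 8 (Proposed new method). What may go wrong: the benzylic acetate ionises before the Friedel–Crafts ring-opening, so that 10 is consumed by self-benzylation, or the opened cyclopropane loses a proton to a styrene instead of forming the C–C bond. The fallback sets out from 8 and 9, returns at 12, and uses known reaction types only. Compound 8 is opened with methanol under Sc(OTf)3 catalysis (alcoholysis of a donor–acceptor cyclopropane) to the γ-methoxy malonate F1. Compound 9 is converted with PBr3 into 4-(benzyloxy)-3-methoxybenzyl bromide F2. The sodium enolate of F1 (NaH, THF/DMF) is C-benzylated with F2 to the quaternary malonate F3. CF3CO2H in CH2Cl2 then ionises the benzylic methyl ether of F3, and intramolecular Friedel–Crafts alkylation closes ring B to 12, the aryl group taking the pseudo-equatorial position trans to C2.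

2. Step 6. What may go wrong: weak enantioface discrimination or slow carbene transfer to the hindered Z-alkene, with the ylide decomposing to carbene dimers. The fallback sets out from 5 and returns at 8. Stereospecific racemic cyclopropanation of 5 with dimethyl diazomalonate and Rh2(esp)2 in CH2Cl2 gives the racemic cis-cyclopropane. Preparative chromatography on a chiral stationary phase then separates 8 from the (2R,3R) enantiomer F4.

3. Step 10. What may go wrong: insufficient thermodynamic bias between the C3 epimers, so that equilibration stalls at a mixture that must be separated and recycled repeatedly. The fallback sets out from 8, returns at 16, and sets C3 on a five-membered lactone before ring B is closed. The γ-methoxy malonate F1 (made from 8 as in the fallback for step 8) is desilylated with Bu4NF and lactonises to the α-carbomethoxy butyrolactone F5. Alkylation of its sodium enolate (NaH, THF) with the bromide F2, anti to the β-substituent, gives the quaternary lactone ester F6. Krapcho dealkoxycarbonylation (LiCl, H2O, DMSO) gives the trans-3,4-disubstituted butyrolactone F7, the strongly favoured epimer of such lactones. CF3CO2H in CH2Cl2 closes ring B by Friedel–Crafts alkylation to the trans-fused tetralin lactone F8, and LiAlH4 reduces F8 to 16.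

**Further compounds**

F1 | step 8 | dimethyl 2-[(1R,2S)-1-[4-(benzyloxy)-3,5-dimethoxyphenyl]-3-{[tert-butyl(diphenyl)silyl]oxy}-1-methoxypropan-2-yl]propanedioate | CO[C@@H](c1cc(OC)c(OCc2ccccc2)c(OC)c1)[C@H](CO[Si](c1ccccc1)(c1ccccc1)C(C)(C)C)C(C(=O)OC)C(=O)OC
F2 | step 8 | 4-(benzyloxy)-3-methoxybenzyl bromide | COc1cc(CBr)ccc1OCc1ccccc1
F3 | step 8 | dimethyl 2-[4-(benzyloxy)-3-methoxybenzyl]-2-[(1R,2S)-1-[4-(benzyloxy)-3,5-dimethoxyphenyl]-3-{[tert-butyl(diphenyl)silyl]oxy}-1-methoxypropan-2-yl]propanedioate | CO[C@@H](c1cc(OC)c(OCc2ccccc2)c(OC)c1)[C@H](CO[Si](c1ccccc1)(c1ccccc1)C(C)(C)C)C(Cc1ccc(OCc2ccccc2)c(OC)c1)(C(=O)OC)C(=O)OC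
F4 | step 6 | dimethyl (2R,3R)-2-[4-(benzyloxy)-3,5-dimethoxyphenyl]-3-({[tert-butyl(diphenyl)silyl]oxy}methyl)cyclopropane-1,1-dicarboxylate (enantiomer of 8) | [C@H]1(c2cc(OC)c(OCc3ccccc3)c(OC)c2)[C@@H](CO[Si](c2ccccc2)(c2ccccc2)C(C)(C)C)C1(C(=O)OC)C(=O)OC
F5 | step 10 | methyl (4S)-4-[(R)-[4-(benzyloxy)-3,5-dimethoxyphenyl](methoxy)methyl]-2-oxooxolane-3-carboxylate | CO[C@@H](c1cc(OC)c(OCc2ccccc2)c(OC)c1)[C@@H]1COC(=O)C1C(=O)OC
F6 | step 10 | methyl (3S,4S)-3-[4-(benzyloxy)-3-methoxybenzyl]-4-[(R)-[4-(benzyloxy)-3,5-dimethoxyphenyl](methoxy)methyl]-2-oxooxolane-3-carboxylate | CO[C@@H](c1cc(OC)c(OCc2ccccc2)c(OC)c1)[C@@H]1COC(=O)[C@@]1(C(=O)OC)Cc1ccc(OCc2ccccc2)c(OC)c1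
F7 | step 10 | (3S,4S)-3-[4-(benzyloxy)-3-methoxybenzyl]-4-[(R)-[4-(benzyloxy)-3,5-dimethoxyphenyl](methoxy)methyl]oxolan-2-one | CO[C@@H](c1cc(OC)c(OCc2ccccc2)c(OC)c1)[C@@H]1COC(=O)[C@H]1Cc1ccc(OCc2ccccc2)c(OC)c1
F8 | step 10 | trans-fused γ-lactone of (1R,2S,3S)-7-(benzyloxy)-1-[4-(benzyloxy)-3,5-dimethoxyphenyl]-2-(hydroxymethyl)-6-methoxy-1,2,3,4-tetrahydronaphthalene-3-carboxylic acid | COc1cc2c(cc1OCc1ccccc1)[C@@H](c1cc(OC)c(OCc3ccccc3)c(OC)c1)[C@@H]1COC(=O)[C@H]1C2
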